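## Retrosynthetic overview

- Ring numbering: O1, C2 (R), C3, C4=C5, C6, with the side chain starting at C1′ on C5. The acrylic acid on C2 is traced back through an enol triflate and a methyl ketone to the CO2Me group of a (2R)-3,6-dihydro-2H-pyran-2-carboxylate.
- The only ring, the dihydropyran, is opened at O1–C6: allylic etherification of an acyclic (4Z) hydroxy ester that carries a primary allylic carbonate.
- Feature the plan rests on: C6(–O1)–C5(–C1′)=C4H is propargyl alcohol that has gained a carbon group at C5 and a C–C bond at C4 cis to C6, and C2(–O1)–C3 beside a carboxyl carbon is a glycidic ester. C5–C1′ and C3–C4 are therefore cut together.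
- The three components are propargyl alcohol, homofarnesylmagnesium bromide (from (2E,6E)-farnesol by one-carbon homologation) and methyl (R)-glycidate.
- Order of events: acyclic skeleton first (step 6), the single ring second (step 8), the acrylic acid last (steps 9–12).

Key step: step 6

Assumption: (2E,6E)-farnesol and methyl (R)-glycidate are bought as single isomers; the target's only stereocentre, C2, is (R) and is the epoxide CH of methyl (R)-glycidate, to which no bond is broken anywhere in the route.

## Route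

Step 1
Reactants: 1 (2E,6E)-farnesol
Product: 2 (2E,6E)-3,7,11-trimethyldodeca-2,6,10-trienal (farnesal)
Conditions: PhI(OAc)2 (1.1 equiv), TEMPO (10 mol%), CH2Cl2, rt
Reagents that add atoms: none
Why: Oxoammonium (TEMPO) oxidation with PhI(OAc)2 as terminal oxidant converts the primary allylic alcohol into the enal without over-oxidation and should not disturb the 2E geometry.

Step 2
Reactants: 2 (2E,6E)-farnesal
Product: 3 (3E,7E)-4,8,12-trimethyltrideca-1,3,7,11-tetraene
Conditions: Ph3PCH3Br, nBuLi, THF, 0 °C; then 2, −78 °C → rt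
Reagents that add atoms: methyltriphenylphosphonium bromide, C[P+](c1ccccc1)(c1ccccc1)c1ccccc1.[Br-]
Why: Wittig methylenation of the enal by the non-stabilised ylide forms the terminal diene by 1,2-addition and leaves the existing E alkenes as they are.

Step 3
Reactants: 3 (3E,7E)-4,8,12-trimethyltrideca-1,3,7,11-tetraene
Product: 5 (3E,7E)-4,8,12-trimethyltrideca-3,7,11-trien-1-ol (homofarnesol), via B-homofarnesyl-9-borabicyclo[3.3.1]nonane 4 (not isolated)
Conditions: 9-BBN (1.05 equiv), THF, 0 °C → rt; then aq NaOH, H2O2, 0 °C → rt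
Reagents that add atoms: hydrogen peroxide, OO
Why: Hydroboration–oxidation with the bulky 9-BBN takes place only at the monosubstituted terminal alkene, with boron on the terminal carbon, so that oxidation gives the primary homoallylic alcohol while the three trisubstituted alkenes stay.

Step 4
Reactants: 5 homofarnesol
Product: 6 (3E,7E)-1-bromo-4,8,12-trimethyltrideca-3,7,11-triene (homofarnesyl bromide)
Conditions: CBr4, PPh3, CH2Cl2, 0 °C
Reagents that add atoms: carbon tetrabromide, BrC(Br)(Br)Br
Why: Appel bromination replaces the primary hydroxyl by SN2 displacement of the alkoxyphosphonium ion under neutral conditions that the trisubstituted alkenes tolerate.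

Step 5
Reactants: 6 homofarnesyl bromide
Product: 7 [(3E,7E)-4,8,12-trimethyltrideca-3,7,11-trien-1-yl]magnesium bromide (homofarnesylmagnesium bromide, titrated THF solution)
Conditions: Mg turnings (I2-activated), THF, 30–40 °C, slow addition
Reagents that add atoms: magnesium, [Mg]
Why: Grignard formation by magnesium insertion into the primary C–Br bond; the homoallylic radical at the metal surface is reduced much faster than it can cyclise, so the 3E geometry should be kept.

Step 6
Reactants: 7 homofarnesylmagnesium bromide; 8 propargyl alcohol; 9 methyl (R)-glycidate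
Product: 12 methyl (2R,4Z,8E,12E)-2-hydroxy-5-(hydroxymethyl)-9,13,17-trimethyloctadeca-4,8,12,16-tetraenoate, via chloromagnesium prop-2-ynoxide 10 (not isolated), via cyclic vinylmagnesium alkoxide 11 (not isolated)
Conditions: 8, iPrMgCl (1.0 equiv), THF, −20 °C; CuI (10 mol%), 7 (1.3 equiv), THF/Et2O, −10 °C → rt; then 9 (1.5 equiv), −40 → −10 °C; aq NH4Cl
Reagents that add atoms: none
Why: The chloromagnesium alkoxide 10 directs the CuI-catalysed addition of 7 across the alkyne in an anti sense, the homofarnesyl group going to the internal carbon (future C5) and magnesium to the terminal carbon (future C4), where it is held cis to the CH2O arm in the five-membered chelate 11. Transmetalation of 11 to copper and SN2 attack at the unsubstituted CH2 of epoxide 9, with retention at the vinyl carbon, form C3–C4, so that C3 ends cis to C6 (4Z), as the later ring needs. The closest known reaction types are the CuI-catalysed anti-carbomagnesiation of propargylic alcohols with electrophilic trapping of the chelated vinylmagnesium, and the copper-catalysed opening of glycidic esters by alkenyl Grignard reagents at the CH2 carbon. No ring is closed and no stereocentre is created: the carbinol carbon C2 is the untouched epoxide CH of 9 and stays (R). The step needs regio- and anti-selectivity in the carbometalation, which the alkoxide chelate secures, and attack at the epoxide CH2 in preference to the ester carbonyl, which the copper catalyst and the low temperature secure. Pre-forming 10 with iPrMgCl saves one equivalent of 7, and the small excess of 7 that remains is consumed by the excess of 9 to give a mono-alcohol that is separable from the diol.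

Step 7
Reactants: 12 diol ester
Product: 13 methyl (2R,4Z,8E,12E)-2-hydroxy-5-{[(methoxycarbonyl)oxy]methyl}-9,13,17-trimethyloctadeca-4,8,12,16-tetraenoate
Conditions: ClCO2Me (1.05 equiv), pyridine, CH2Cl2, −30 → 0 °C
Reagents that add atoms: methyl chloroformate, COC(=O)Cl
Why: Chemoselective acylation, in which the unhindered primary allylic hydroxyl reacts with one equivalent of chloroformate at low temperature far faster than the secondary hydroxyl, which is hindered and deactivated by the neighbouring ester.

Step 8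
Reactants: 13 primary allylic carbonate
Product: 14 methyl (2R)-5-[(3E,7E)-4,8,12-trimethyltrideca-3,7,11-trien-1-yl]-3,6-dihydro-2H-pyran-2-carboxylate
Conditions: Pd(PPh3)4 (5 mol%), THF (0.01 M), rt → 40 °C
Reagents that add atoms: none
Why: Tsuji–Trost allylic etherification, in which zerovalent palladium ionises the carbonate to a 2-substituted π-allyl complex with C3 in the anti position inherited from the 4Z alkene, the methoxide set free by decarboxylation deprotonates the C2 hydroxyl, and the alkoxide attacks the CH2 terminus C6 to close the six-membered ring (the four-membered alternative through C4 is not competitive) without touching the C2–O bond, so (R) is kept.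

Step 9
Reactants: 14 dihydropyran methyl ester
Product: 15 (2R)-N-methoxy-N-methyl-5-[(3E,7E)-4,8,12-trimethyltrideca-3,7,11-trien-1-yl]-3,6-dihydro-2H-pyran-2-carboxamide
Conditions: MeNHOMe·HCl (1.5 equiv), iPrMgCl (3.0 equiv), THF, −20 °C; aq NH4Cl
Reagents that add atoms: N,O-dimethylhydroxylamine hydrochloride, CNOC.Cl
Why: Aminolysis of the methyl ester by the magnesium amide of N,O-dimethylhydroxylamine gives the Weinreb amide at −20 °C, conditions under which α-alkoxy stereocentres are normally preserved.

Step 10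
Reactants: 15 Weinreb amide
Product: 17 1-{(2R)-5-[(3E,7E)-4,8,12-trimethyltrideca-3,7,11-trien-1-yl]-3,6-dihydro-2H-pyran-2-yl}ethan-1-one, via magnesium hemiaminal chelate 16 (not isolated)
Conditions: MeMgBr (1.5 equiv), THF, −78 → 0 °C; aq NH4Cl
Reagents that add atoms: methylmagnesium bromide, C[Mg]Br
Why: Weinreb ketone synthesis, in which MeMgBr adds once and the N-methoxy magnesium chelate 16 holds until work-up, so that neither over-addition nor enolisation at C2 should take place.

Step 11
Reactants: 17 methyl ketone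
Product: 19 1-{(2R)-5-[(3E,7E)-4,8,12-trimethyltrideca-3,7,11-trien-1-yl]-3,6-dihydro-2H-pyran-2-yl}ethenyl trifluoromethanesulfonate, via potassium enolate 18 (not isolated)
Conditions: KN(SiMe3)2 (1.1 equiv), THF, −78 °C; then PhNTf2, −78 → −20 °C; aq NH4Cl
Reagents that add atoms: N-phenylbis(trifluoromethanesulfonimide), O=S(=O)(N(c1ccccc1)S(=O)(=O)C(F)(F)F)C(F)(F)F
Why: Kinetic deprotonation by the bulky amide base at −78 °C takes the unhindered methyl protons in preference to the hindered C2–H beside the ring oxygen, and O-triflation of the terminal enolate by PhNTf2 gives the 1,1-disubstituted enol triflate with C2 untouched.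

Step 12
Reactants: 19 enol triflate
Product: 21 2-{(2R)-5-[(3E,7E)-4,8,12-trimethyltrideca-3,7,11-trien-1-yl]-3,6-dihydro-2H-pyran-2-yl}prop-2-enoic acid (CNP0171598.2), via mixed acetic anhydride 20 (not isolated)
Conditions: Pd(OAc)2 (5 mol%), PPh3 (10 mol%), KOAc (4 equiv), CO (1 atm), DMF, rt → 50 °C; then H2O, work-up at pH 3
Reagents that add atoms: carbon monoxide, [C-]#[O+]; potassium acetate, CC(=O)[O-].[K+]; water, O (the hydroxyl oxygen of the acid comes from acetate or from water, depending on which carbonyl of 20 is hydrolysed)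
Why: Palladium-catalysed hydroxycarbonylation, in which oxidative addition of the vinyl triflate to zerovalent palladium, CO insertion and capture of the acylpalladium by acetate give the mixed anhydride 20, which aqueous work-up hydrolyses to the acrylic acid while the stereocentre and the trisubstituted alkenes take no part.

## Compound list

1 | (2E,6E)-farnesol | OC/C=C(\C)CC/C=C(\C)CCC=C(C)C | starting material
2 | (2E,6E)-3,7,11-trimethyldodeca-2,6,10-trienal (farnesal) | O=C/C=C(\C)CC/C=C(\C)CCC=C(C)C | intermediate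
3 | (3E,7E)-4,8,12-trimethyltrideca-1,3,7,11-tetraene | C=C/C=C(\C)CC/C=C(\C)CCC=C(C)C | intermediate
4 | 9-[(3E,7E)-4,8,12-trimethyltrideca-3,7,11-trien-1-yl]-9-borabicyclo[3.3.1]nonane (not isolated) | B1(CC/C=C(\C)CC/C=C(\C)CCC=C(C)C)C2CCCC1CCC2 | intermediate
5 | (3E,7E)-4,8,12-trimethyltrideca-3,7,11-trien-1-ol (homofarnesol) | OCC/C=C(\C)CC/C=C(\C)CCC=C(C)C | intermediate
6 | (3E,7E)-1-bromo-4,8,12-trimethyltrideca-3,7,11-triene (homofarnesyl bromide) | BrCC/C=C(\C)CC/C=C(\C)CCC=C(C)C | intermediate
7 | [(3E,7E)-4,8,12-trimethyltrideca-3,7,11-trien-1-yl]magnesium bromide | Br[Mg]CC/C=C(\C)CC/C=C(\C)CCC=C(C)C | intermediate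
8 | propargyl alcohol | C#CCO | starting material
9 | methyl (R)-glycidate | COC(=O)[C@H]1CO1 | starting material
10 | chloromagnesium prop-2-ynoxide (not isolated) | C#CCO[Mg]Cl | intermediate
11 | 4-[(3E,7E)-4,8,12-trimethyltrideca-3,7,11-trien-1-yl]-2,5-dihydro-1,2-oxamagnesole, the cyclic vinylmagnesium alkoxide (not isolated) | [Mg]1OCC(CC/C=C(\C)CC/C=C(\C)CCC=C(C)C)=C1 | intermediate
12 | methyl (2R,4Z,8E,12E)-2-hydroxy-5-(hydroxymethyl)-9,13,17-trimethyloctadeca-4,8,12,16-tetraenoate | COC(=O)[C@H](O)C/C=C(\CO)CC/C=C(\C)CC/C=C(\C)CCC=C(C)C | intermediate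
13 | methyl (2R,4Z,8E,12E)-2-hydroxy-5-{[(methoxycarbonyl)oxy]methyl}-9,13,17-trimethyloctadeca-4,8,12,16-tetraenoate | COC(=O)[C@H](O)C/C=C(\COC(=O)OC)CC/C=C(\C)CC/C=C(\C)CCC=C(C)C | intermediate
14 | methyl (2R)-5-[(3E,7E)-4,8,12-trimethyltrideca-3,7,11-trien-1-yl]-3,6-dihydro-2H-pyran-2-carboxylate | COC(=O)[C@H]1CC=C(CC/C=C(\C)CC/C=C(\C)CCC=C(C)C)CO1 | intermediate
15 | (2R)-N-methoxy-N-methyl-5-[(3E,7E)-4,8,12-trimethyltrideca-3,7,11-trien-1-yl]-3,6-dihydro-2H-pyran-2-carboxamide | CON(C)C(=O)[C@H]1CC=C(CC/C=C(\C)CC/C=C(\C)CCC=C(C)C)CO1 | intermediate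
16 | bromomagnesium salt of the tetrahedral methyl adduct of 15 (hemiaminal chelate, carbinol carbon undefined; not isolated) | CON(C)C(C)(O[Mg]Br)[C@H]1CC=C(CC/C=C(\C)CC/C=C(\C)CCC=C(C)C)CO1 | intermediate
17 | 1-{(2R)-5-[(3E,7E)-4,8,12-trimethyltrideca-3,7,11-trien-1-yl]-3,6-dihydro-2H-pyran-2-yl}ethan-1-one | CC(=O)[C@H]1CC=C(CC/C=C(\C)CC/C=C(\C)CCC=C(C)C)CO1 | intermediate
18 | potassium 1-{(2R)-5-[(3E,7E)-4,8,12-trimethyltrideca-3,7,11-trien-1-yl]-3,6-dihydro-2H-pyran-2-yl}ethenolate (not isolated) | [K+].C=C([O-])[C@H]1CC=C(CC/C=C(\C)CC/C=C(\C)CCC=C(C)C)CO1 | intermediate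
19 | 1-{(2R)-5-[(3E,7E)-4,8,12-trimethyltrideca-3,7,11-trien-1-yl]-3,6-dihydro-2H-pyran-2-yl}ethenyl trifluoromethanesulfonate | C=C(OS(=O)(=O)C(F)(F)F)[C@H]1CC=C(CC/C=C(\C)CC/C=C(\C)CCC=C(C)C)CO1 | intermediate
20 | acetic 2-{(2R)-5-[(3E,7E)-4,8,12-trimethyltrideca-3,7,11-trien-1-yl]-3,6-dihydro-2H-pyran-2-yl}prop-2-enoic anhydride (not isolated) | C=C(C(=O)OC(C)=O)[C@H]1CC=C(CC/C=C(\C)CC/C=C(\C)CCC=C(C)C)CO1 | intermediate
21 | 2-{(2R)-5-[(3E,7E)-4,8,12-trimethyltrideca-3,7,11-trien-1-yl]-3,6-dihydro-2H-pyran-2-yl}prop-2-enoic acid (CNP0171598.2) | C=C(C(=O)O)[C@H]1CC=C(CC/C=C(\C)CC/C=C(\C)CCC=C(C)C)CO1 | target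

## Step count and risks

Total step count: 12. Longest linear sequence: 12 steps (1 → 21); 8 and 9 enter at step 6 as bought.

Steps most likely to fail:

1. Step 6. The chelated vinylmagnesium 11 may pass its vinyl group to copper too slowly. Then opening of the epoxide by halide, addition to the ester carbonyl, or protonation of the vinyl–metal bond would compete, and residual 7 would consume the glycidate. Fallback, setting out from 7 and 8 (through 10 and 11 as in step 6) and returning at 12: the carbomagnesiation mixture is quenched with I2 at −20 °C instead of with 9, to give (2Z)-3-iodo-2-[(3E,7E)-4,8,12-trimethyltrideca-3,7,11-trien-1-yl]prop-2-en-1-ol F1. TBSCl and imidazole in DMF give tert-butyl{[(2Z)-3-iodo-2-[(3E,7E)-4,8,12-trimethyltrideca-3,7,11-trien-1-yl]prop-2-en-1-yl]oxy}dimethylsilane F2. Iodine–lithium exchange (tBuLi, 2 equiv, Et2O, −78 °C), transmetalation with MgBr2·OEt2, CuI (10 mol%) and addition of 9 at −40 °C give the unchelated, more reactive vinyl metal route to methyl (2R,4Z,8E,12E)-5-{[(tert-butyldimethylsilyl)oxy]methyl}-2-hydroxy-9,13,17-trimethyloctadeca-4,8,12,16-tetraenoate F3. Bu4NF buffered with AcOH in THF then releases 12.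

2. Step 8. The closure needs the alkoxide to reach the far terminus of the π-allyl unit through a ring that contains all three allyl carbons. Capture of the π-allyl complex by methoxide, elimination to a diene, or anti-to-syn isomerisation followed by intermolecular etherification may overtake it. Fallback, setting out from 12 and returning at 14: MsCl, LiCl and 2,4,6-collidine in DMF at 0 °C convert only the allylic hydroxyl into the chloride, methyl (2R,4Z,8E,12E)-5-(chloromethyl)-2-hydroxy-9,13,17-trimethyloctadeca-4,8,12,16-tetraenoate F4. NaH (1.0 equiv) with catalytic Bu4NI in THF at 0 °C then closes O1–C6 by a 6-exo-tet Williamson displacement to give 14; the limiting amount of base and the low temperature guard C2.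

3. Step 11. Enolisation may not be fully regioselective; deprotonation at C2 would erode the configuration or lead to the isomeric tetrasubstituted enol triflate. Fallback, setting out from 14 and returning at 20 (and so 21), with no enolate next to C2:
   - iBu2AlH in CH2Cl2 at −78 °C gives (2R)-5-[(3E,7E)-4,8,12-trimethyltrideca-3,7,11-trien-1-yl]-3,6-dihydro-2H-pyran-2-carbaldehyde F5.
   - Ohira–Bestmann alkynylation (dimethyl (1-diazo-2-oxopropyl)phosphonate, K2CO3, MeOH, 0 °C → rt) gives (2R)-2-ethynyl-5-[(3E,7E)-4,8,12-trimethyltrideca-3,7,11-trien-1-yl]-3,6-dihydro-2H-pyran F6.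
   - Hydrostannation of this propargylic ether with Bu3SnH and catalytic Mo(CO)3(CNtBu)3 in THF at 55 °C, which places tin on the internal carbon, gives tributyl(1-{(2R)-5-[(3E,7E)-4,8,12-trimethyltrideca-3,7,11-trien-1-yl]-3,6-dihydro-2H-pyran-2-yl}ethenyl)stannane F7.
   - I2 in CH2Cl2 at 0 °C gives (2R)-2-(1-iodoethenyl)-5-[(3E,7E)-4,8,12-trimethyltrideca-3,7,11-trien-1-yl]-3,6-dihydro-2H-pyran F8.
   - F8 is carbonylated under the conditions of step 12 to 20 and then 21.

## Further compounds

F1 | step 6 | (2Z)-3-iodo-2-[(3E,7E)-4,8,12-trimethyltrideca-3,7,11-trien-1-yl]prop-2-en-1-ol | OC/C(=C\I)CC/C=C(\C)CC/C=C(\C)CCC=C(C)C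
F2 | step 6 | tert-butyl{[(2Z)-3-iodo-2-[(3E,7E)-4,8,12-trimethyltrideca-3,7,11-trien-1-yl]prop-2-en-1-yl]oxy}dimethylsilane | CC(C)(C)[Si](C)(C)OC/C(=C\I)CC/C=C(\C)CC/C=C(\C)CCC=C(C)C
F3 | step 6 | methyl (2R,4Z,8E,12E)-5-{[(tert-butyldimethylsilyl)oxy]methyl}-2-hydroxy-9,13,17-trimethyloctadeca-4,8,12,16-tetraenoate | COC(=O)[C@H](O)C/C=C(\CO[Si](C)(C)C(C)(C)C)CC/C=C(\C)CC/C=C(\C)CCC=C(C)C
F4 | step 8 | methyl (2R,4Z,8E,12E)-5-(chloromethyl)-2-hydroxy-9,13,17-trimethyloctadeca-4,8,12,16-tetraenoate | COC(=O)[C@H](O)C/C=C(\CCl)CC/C=C(\C)CC/C=C(\C)CCC=C(C)C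
F5 | step 11 | (2R)-5-[(3E,7E)-4,8,12-trimethyltrideca-3,7,11-trien-1-yl]-3,6-dihydro-2H-pyran-2-carbaldehyde | O=C[C@H]1CC=C(CC/C=C(\C)CC/C=C(\C)CCC=C(C)C)CO1
F6 | step 11 | (2R)-2-ethynyl-5-[(3E,7E)-4,8,12-trimethyltrideca-3,7,11-trien-1-yl]-3,6-dihydro-2H-pyran | C#C[C@H]1CC=C(CC/C=C(\C)CC/C=C(\C)CCC=C(C)C)CO1
F7 | step 11 | tributyl(1-{(2R)-5-[(3E,7E)-4,8,12-trimethyltrideca-3,7,11-trien-1-yl]-3,6-dihydro-2H-pyran-2-yl}ethenyl)stannane | C=C([Sn](CCCC)(CCCC)CCCC)[C@H]1CC=C(CC/C=C(\C)CC/C=C(\C)CCC=C(C)C)CO1
F8 | step 11 | (2R)-2-(1-iodoethenyl)-5-[(3E,7E)-4,8,12-trimethyltrideca-3,7,11-trien-1-yl]-3,6-dihydro-2H-pyran | C=C(I)[C@H]1CC=C(CC/C=C(\C)CC/C=C(\C)CCC=C(C)C)CO1
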